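**Retrosynthetic overview**

1. Target numbering (11-oxabicyclo[8.1.0]undec-4-ene): C1/C10 are the oxirane carbons (CHO on C10), C4(Me)=C5 is the ring olefin, C6 and C8 carry the acetates, C7 the isopropyl group. The strategy rests on the Z-trisubstituted C4=C5 double bond of the ten-membered carbocycle, a ring-cis olefin of the kind left behind when SO2 is expelled from a C5–SO2–C4 bridge.
2. Endgame, read backwards: CHO from CH2OH; oxirane from Sharpless epoxidation of the exocyclic allylic alcohol on C10=C1; acetates from the acetonide; all starting from diene 28.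
3. Key disconnection: 28 from the eleven-membered sulfone 25 by Ramberg–Bäcklund ring contraction (C4–C5 bond). 25 comes from thioether 24, closed from an open chain by intramolecular thiolate alkylation (S–C4 bond).
4. Open chain: C10=C1 by Horner–Wadsworth–Emmons reaction of γ-keto phosphonate 11 with the lactol of (R)-γ-valerolactone; C9 from ICH2Cl; C6/C7 by Evans syn-aldol; C8 by hydroxyl-directed syn reduction.
5. Order of ring formation: 1,3-dioxane (acetonide), then eleven-membered thiacycle, then ten-membered carbocycle (key step), then oxirane.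

Key step: step 19

Assumptions: 2-[(4-methoxybenzyl)oxy]acetaldehyde 4 and (R)-γ-valerolactone 12 are taken as purchasable. The PMB ether is used because a plain benzyl ether could not be removed later beside the ring olefin. The C4 configuration is erased in step 19, so racemic lactone would serve as well; the R enantiomer only keeps every intermediate a single stereoisomer. A TBDPS ether is used on the C10 hydroxymethyl group so that it outlasts the acidic acetonide removal. Both ring double bonds of 28 are ring-cis; by CIP rules C4=C5 is Z and C10=C1 is E, because the silyloxymethyl group outranks the ring CH2.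

**Route**

Step 1
Reactants: 1 (4R)-4-benzyl-1,3-oxazolidin-2-one; 2 3-methylbutanoyl chloride
Product: 3 (4R)-4-benzyl-3-(3-methylbutanoyl)-1,3-oxazolidin-2-one
Conditions: n-BuLi, THF, −78 °C; then 2, −78 → 0 °C
Reagents that add atoms: none
Why: N-acylation of the lithiated oxazolidinone by the acid chloride is the standard way to the Evans imide and touches no stereocentre.

Step 2
Reactants: 3 imide; 4 2-[(4-methoxybenzyl)oxy]acetaldehyde
Product: 5 aldol adduct (4R)-4-benzyl-3-{(2R,3R)-3-hydroxy-4-[(4-methoxybenzyl)oxy]-2-(propan-2-yl)butanoyl}-1,3-oxazolidin-2-one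
Conditions: Bu2BOTf, iPr2NEt, CH2Cl2, −78 → 0 °C; then aq. NaH2PO4/Na2HPO4 (pH 7), MeOH, 30% H2O2, 0 °C
Reagents that add atoms: none
Why: Evans syn-aldol reaction: the Z-boron enolate reacts through a closed Zimmerman–Traxler chair in which the benzyl group of the R auxiliary shields one enolate face, so C7 and C6 should be set syn in the required absolute sense.

Step 3
Reactants: 5 aldol adduct
Product: 6 Weinreb amide (2R,3R)-3-hydroxy-N-methoxy-4-[(4-methoxybenzyl)oxy]-N-methyl-2-(propan-2-yl)butanamide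
Conditions: MeNH(OMe)·HCl, AlMe3, CH2Cl2, −10 °C → rt
Reagents that add atoms: N,O-dimethylhydroxylamine hydrochloride, CNOC.Cl
Why: Weinreb transamidation with the aluminium amide is directed to the exocyclic carbonyl by the aluminium alkoxide of the free C6 hydroxyl, releases the auxiliary and gives an acyl donor that stops at the ketone stage.

Step 4
Reactants: 6 Weinreb amide
Product: 7 silyl ether (2R,3R)-N-methoxy-4-[(4-methoxybenzyl)oxy]-N-methyl-2-(propan-2-yl)-3-[(triethylsilyl)oxy]butanamide
Conditions: Et3SiOTf, 2,6-lutidine, CH2Cl2, −78 → 0 °C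
Reagents that add atoms: triethylsilyl trifluoromethanesulfonate, CC[Si](CC)(CC)OS(=O)(=O)C(F)(F)F
Why: Silylation of the hindered secondary alcohol with a silyl triflate blocks attack of this oxygen on the chloromethyl group (furanone formation) in steps 5 and 6, and the triethylsilyl group can later be removed beside the PMB ether.

Step 5
Reactants: 7 silyl ether; 8 chloroiodomethane
Product: 9 chloromethyl ketone (3R,4R)-1-chloro-5-[(4-methoxybenzyl)oxy]-3-(propan-2-yl)-4-[(triethylsilyl)oxy]pentan-2-one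
Conditions: MeLi·LiBr added to 7 and 8, THF, −78 °C; then sat. aq. NH4Cl
Reagents that add atoms: none
Why: Chloromethyllithium, made by iodine–lithium exchange in the presence of the amide, adds once to the Weinreb amide (carbenoid acylation) to give a chelated adduct that collapses to the α-chloro ketone only on work-up, bringing in C9 without over-addition or epimerisation at C7.

Step 6
Reactants: 9 chloromethyl ketone; 10 triethyl phosphonoacetate
Product: 11 keto phosphonate ethyl (5R,6R)-2-(diethoxyphosphoryl)-7-[(4-methoxybenzyl)oxy]-4-oxo-5-(propan-2-yl)-6-[(triethylsilyl)oxy]heptanoate (both epimers at C2)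
Conditions: 10, NaH, THF, 0 °C; then 9, NaI (cat.), 0 °C → rt
Reagents that add atoms: none
Why: SN2 alkylation of the sodium phosphonoacetate by the reactive α-halo ketone (iodide catalysis) forms the C9–C10 bond; the epimeric centre at the phosphonate carbon disappears in step 8.

Step 7
Reactants: 12 (R)-γ-valerolactone
Product: 13 lactol (5R)-5-methyloxolan-2-ol (anomer mixture)
Conditions: iBu2AlH, CH2Cl2, −78 °C; aq. potassium sodium tartrate
Reagents that add atoms: none
Why: Half-reduction of a γ-lactone by iBu2AlH stops at the aluminium hemiacetal at −78 °C and leaves the stereocentre untouched.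

Step 8
Reactants: 11 keto phosphonate; 13 lactol
Product: 14 enoate ethyl (2E,6R)-6-hydroxy-2-{(3R,4R)-5-[(4-methoxybenzyl)oxy]-2-oxo-3-(propan-2-yl)-4-[(triethylsilyl)oxy]pentyl}hept-2-enoate
Conditions: NaH, THF, 0 °C; then 13 (2 equiv), 0 °C → rt
Reagents that add atoms: none
Why: Horner–Wadsworth–Emmons olefination of the ring-opened lactol with the α-substituted phosphonoacetate anion should give mainly the enoate with ester and chain trans (E), the geometry that becomes the ring-cis C10=C1 olefin; the minor Z isomer is removed by chromatography.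

Step 9
Reactants: 14 enoate
Product: 15 hydroxy ketone ethyl (2E,6R)-6-hydroxy-2-{(3R,4R)-4-hydroxy-5-[(4-methoxybenzyl)oxy]-2-oxo-3-(propan-2-yl)pentyl}hept-2-enoate
Conditions: PPTS, MeOH, rt
Reagents that add atoms: none
Why: Acid-catalysed methanolysis of the triethylsilyl ether frees the C6 hydroxyl that must direct the reduction, and leaves PMB ether, ester and enoate intact.

Step 10
Reactants: 15 hydroxy ketone
Product: 16 triol ethyl (2E,6R)-2-{(2R,3S,4R)-2,4-dihydroxy-5-[(4-methoxybenzyl)oxy]-3-(propan-2-yl)pentyl}-6-hydroxyhept-2-enoate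
Conditions: Et2BOMe, THF/MeOH (4:1), −78 °C; NaBH4, −78 °C; then AcOH, MeOH co-evaporation
Reagents that add atoms: none
Why: Narasaka–Prasad reduction: Et2BOMe ties the C6 hydroxyl and the C8 ketone into a six-membered boron chelate that hydride attacks axially, which should give the 1,3-syn diol and thus the all-syn C6/C7/C8 triad, the enoate being inert at −78 °C.

Step 11
Reactants: 16 triol
Product: 17 acetonide ethyl (2E,6R)-6-hydroxy-2-({(4R,5S,6R)-6-{[(4-methoxybenzyl)oxy]methyl}-2,2-dimethyl-5-(propan-2-yl)-1,3-dioxan-4-yl}methyl)hept-2-enoate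
Conditions: Me2C(OMe)2, PPTS, CH2Cl2, rt
Reagents that add atoms: 2,2-dimethoxypropane, COC(C)(C)OC
Why: Acid-catalysed transketalisation of the syn-1,3-diol gives the 1,3-dioxane faster than the C8 hydroxyl can lactonise onto the enoate, and the remote C4 hydroxyl is returned free on aqueous work-up.

Step 12
Reactants: 17 acetonide ester
Product: 18 diol (2E,6R)-2-({(4R,5S,6R)-6-{[(4-methoxybenzyl)oxy]methyl}-2,2-dimethyl-5-(propan-2-yl)-1,3-dioxan-4-yl}methyl)hept-2-ene-1,6-diol
Conditions: iBu2AlH, CH2Cl2, −78 °C; aq. potassium sodium tartrate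
Reagents that add atoms: none
Why: 1,2-Reduction of the enoate by iBu2AlH gives the allylic alcohol without touching ketal, PMB ether or olefin geometry.

Step 13
Reactants: 18 diol
Product: 19 silyl ether (2R,5E)-7-[(tert-butyldiphenylsilyl)oxy]-6-({(4R,5S,6R)-6-{[(4-methoxybenzyl)oxy]methyl}-2,2-dimethyl-5-(propan-2-yl)-1,3-dioxan-4-yl}methyl)hept-5-en-2-ol
Conditions: TBDPSCl, imidazole, CH2Cl2, 0 °C
Reagents that add atoms: tert-butyl(chloro)diphenylsilane, CC(C)(C)[Si](Cl)(c1ccccc1)c1ccccc1
Why: The bulky silyl chloride silylates the primary allylic alcohol selectively over the secondary C4 alcohol, and the TBDPS ether is robust enough for the acidic acetonide removal in step 20.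

Step 14
Reactants: 19 silyl ether
Product: 20 mesylate (2R,5E)-7-[(tert-butyldiphenylsilyl)oxy]-6-({(4R,5S,6R)-6-{[(4-methoxybenzyl)oxy]methyl}-2,2-dimethyl-5-(propan-2-yl)-1,3-dioxan-4-yl}methyl)hept-5-en-2-yl methanesulfonate
Conditions: MsCl, Et3N, CH2Cl2, 0 °C
Reagents that add atoms: methanesulfonyl chloride, CS(Cl)(=O)=O
Why: Mesylation turns the secondary C4 alcohol into the leaving group for ring closure, with retention at this stage.

Step 15
Reactants: 20 mesylate
Product: 21 primary alcohol (2R,5E)-7-[(tert-butyldiphenylsilyl)oxy]-6-{[(4R,5S,6R)-6-(hydroxymethyl)-2,2-dimethyl-5-(propan-2-yl)-1,3-dioxan-4-yl]methyl}hept-5-en-2-yl methanesulfonate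
Conditions: DDQ, CH2Cl2/aq. NaH2PO4/Na2HPO4 (pH 7), 0 °C → rt
Reagents that add atoms: none
Why: Oxidative PMB cleavage by DDQ (hydride abstraction, hydrolysis of the oxocarbenium ion) frees the C5 alcohol under buffered conditions that spare olefin, mesylate, silyl ether and ketal.

Step 16
Reactants: 21 primary alcohol
Product: 22 thioacetate, compound 21 with the CH2OH group converted into CH2SC(O)CH3
Conditions: PPh3, DIAD, AcSH, THF, 0 °C → rt
Reagents that add atoms: thioacetic acid, CC(=O)S
Why: Mitsunobu thioesterification of the primary alcohol places sulfur on C5 under neutral conditions that the secondary mesylate tolerates.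

Step 17
Reactants: 22 thioacetate
Product: 24 eleven-membered thioether (1R,4S,7E,10R,14S)-8-{[(tert-butyldiphenylsilyl)oxy]methyl}-4,12,12-trimethyl-14-(propan-2-yl)-11,13-dioxa-3-thiabicyclo[8.3.1]tetradec-7-ene, via mesylate thiol 23 (not isolated)
Conditions: Cs2CO3, degassed DMF/MeOH (9:1), 1 mM, syringe-pump addition, 45 °C
Reagents that add atoms: none
Why: Methanolysis of the thioacetate gives the caesium thiolate, which closes the eleven-membered ring by intramolecular SN2 displacement of the C4 mesylate with inversion (11-exo-tet); high dilution and the caesium counter-ion favour cyclisation over oligomerisation.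

Step 18
Reactants: 24 thioether
Product: 25 eleven-membered sulfone (1R,4S,7E,10R,14S)-8-{[(tert-butyldiphenylsilyl)oxy]methyl}-4,12,12-trimethyl-14-(propan-2-yl)-11,13-dioxa-3-thiabicyclo[8.3.1]tetradec-7-ene 3,3-dioxide
Conditions: (NH4)6Mo7O24·4H2O (cat.), 30% H2O2, EtOH, 0 °C → rt
Reagents that add atoms: hydrogen peroxide, OO
Why: Molybdate-catalysed peroxide oxidation takes the sulfide through the sulfoxide to the sulfone and is chemoselective for sulfur over the trisubstituted olefin, which a peracid would epoxidise.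

Step 19
Reactants: 25 eleven-membered sulfone
Product: 28 diene acetonide (1S,2Z,6E,9R,13S)-7-{[(tert-butyldiphenylsilyl)oxy]methyl}-3,11,11-trimethyl-13-(propan-2-yl)-10,12-dioxabicyclo[7.3.1]trideca-2,6-diene, via α-bromo sulfone 26 (not isolated), via episulfone 27 (not isolated)
Conditions: KOH/Al2O3, CBr2F2, tBuOH/CH2Cl2, 0 °C → rt
Reagents that add atoms: none
Why: Ramberg–Bäcklund reaction with in situ halogenation: KOH on alumina forms the α-sulfonyl carbanion at C5, CBr2F2 brominates it to 26, the C4 carbanion then displaces bromide in a 1,3-elimination to episulfone 27, and 27 loses SO2 cheletropically to leave the C4=C5 olefin. The closest known reaction type is the contraction of medium and large cyclic sulfones to cycloalkenes under these conditions. The ten-membered carbocycle is closed by a 3-exo-tet displacement inside the eleven-membered ring, so the one new ring bond (C4–C5) forms in a three-membered ring and the medium ring arises by contraction, not by end-to-end cyclisation. No stereocentre is created: the centre at C4 of 25 is destroyed, and C6, C7 and C8 carry no acidic hydrogen. The step needs the Z (ring-cis) geometry, expected because the cis-fused episulfone is the one the eleven-membered ring accommodates and SO2 loss is stereospecific; it also needs bromination to outrun β-elimination of the C6 oxygen, which is helped by that oxygen being a poor ketal alkoxide leaving group held in the dioxane, while the difluorocarbene released from CBr2F2 spares the C10=C1 olefin.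

Step 20
Reactants: 28 diene acetonide
Product: 29 diol (1R,2S,3S,4Z,8E)-9-{[(tert-butyldiphenylsilyl)oxy]methyl}-5-methyl-2-(propan-2-yl)cyclodeca-4,8-diene-1,3-diol
Conditions: PPTS, MeOH, 40 °C
Reagents that add atoms: none
Why: Acid-catalysed transketalisation to methanol removes the acetonide while the primary TBDPS ether survives, and the mild acid should avoid ionisation at the allylic C6 oxygen and transannular reactions of the 1,5-diene.

Step 21
Reactants: 29 diol
Product: 30 diacetate (1R,2S,3S,4Z,8E)-9-{[(tert-butyldiphenylsilyl)oxy]methyl}-5-methyl-2-(propan-2-yl)cyclodeca-4,8-diene-1,3-diyl diacetate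
Conditions: Ac2O, pyridine, DMAP, CH2Cl2, rt
Reagents that add atoms: acetic anhydride, CC(=O)OC(C)=O
Why: DMAP-catalysed acylation esterifies both hindered secondary alcohols without affecting any stereocentre.

Step 22
Reactants: 30 diacetate
Product: 31 allylic alcohol (1R,2S,3S,4Z,8E)-9-(hydroxymethyl)-5-methyl-2-(propan-2-yl)cyclodeca-4,8-diene-1,3-diyl diacetate
Conditions: HF·pyridine, pyridine, THF, 0 °C → rt
Reagents that add atoms: none
Why: Buffered fluoride cleavage of the silyl ether frees the primary allylic alcohol without acetate migration or hydrolysis.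

Step 23
Reactants: 31 allylic alcohol
Product: 32 epoxy alcohol (1R,4Z,6S,7S,8R,10R)-10-(hydroxymethyl)-4-methyl-7-(propan-2-yl)-11-oxabicyclo[8.1.0]undec-4-ene-6,8-diyl diacetate
Conditions: Ti(OiPr)4, D-(−)-diethyl tartrate, tBuOOH, 4 Å molecular sieves, CH2Cl2, −25 °C
Reagents that add atoms: tert-butyl hydroperoxide, CC(C)(C)OO
Why: Sharpless asymmetric epoxidation: the titanium tartrate complex binds the primary allylic alcohol and delivers oxygen syn-stereospecifically to the face set by D-(−)-diethyl tartrate (the enantiomer that gives 2R,3R epoxy alcohols from 2,3E-disubstituted allylic alcohols), which sets C1 and C10, while the C4=C5 olefin, an allylic acetate without free hydroxyl, does not react.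

Step 24
Reactants: 32 epoxy alcohol
Product: 33 target (1R,4Z,6S,7S,8R,10S)-10-formyl-4-methyl-7-(propan-2-yl)-11-oxabicyclo[8.1.0]undec-4-ene-6,8-diyl diacetate
Conditions: Dess–Martin periodinane, NaHCO3, CH2Cl2, 0 °C → rt
Reagents that add atoms: none
Why: Dess–Martin oxidation of the primary epoxy alcohol gives the aldehyde under buffered conditions; the adjacent C10 is quaternary, so no epimerisation is possible.

**Compound list**

1 | (4R)-4-benzyl-1,3-oxazolidin-2-one | O=C1N[C@H](Cc2ccccc2)CO1 | starting material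
2 | 3-methylbutanoyl chloride | CC(C)CC(Cl)=O | starting material
3 | (4R)-4-benzyl-3-(3-methylbutanoyl)-1,3-oxazolidin-2-one | CC(C)CC(=O)N1C(=O)OC[C@H]1Cc1ccccc1 | intermediate
4 | 2-[(4-methoxybenzyl)oxy]acetaldehyde | COc1ccc(COCC=O)cc1 | starting material
5 | (4R)-4-benzyl-3-{(2R,3R)-3-hydroxy-4-[(4-methoxybenzyl)oxy]-2-(propan-2-yl)butanoyl}-1,3-oxazolidin-2-one | COc1ccc(COC[C@H](O)[C@@H](C(C)C)C(=O)N2C(=O)OC[C@H]2Cc2ccccc2)cc1 | intermediate
6 | (2R,3R)-3-hydroxy-N-methoxy-4-[(4-methoxybenzyl)oxy]-N-methyl-2-(propan-2-yl)butanamide | COc1ccc(COC[C@H](O)[C@@H](C(C)C)C(=O)N(C)OC)cc1 | intermediate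
7 | (2R,3R)-N-methoxy-4-[(4-methoxybenzyl)oxy]-N-methyl-2-(propan-2-yl)-3-[(triethylsilyl)oxy]butanamide | COc1ccc(COC[C@H](O[Si](CC)(CC)CC)[C@@H](C(C)C)C(=O)N(C)OC)cc1 | intermediate
8 | chloroiodomethane | ClCI | starting material
9 | (3R,4R)-1-chloro-5-[(4-methoxybenzyl)oxy]-3-(propan-2-yl)-4-[(triethylsilyl)oxy]pentan-2-one | COc1ccc(COC[C@H](O[Si](CC)(CC)CC)[C@@H](C(C)C)C(=O)CCl)cc1 | intermediate
10 | triethyl phosphonoacetate | CCOC(=O)CP(=O)(OCC)OCC | starting material
11 | ethyl (5R,6R)-2-(diethoxyphosphoryl)-7-[(4-methoxybenzyl)oxy]-4-oxo-5-(propan-2-yl)-6-[(triethylsilyl)oxy]heptanoate, both epimers at C2 | COc1ccc(COC[C@H](O[Si](CC)(CC)CC)[C@@H](C(C)C)C(=O)CC(C(=O)OCC)P(=O)(OCC)OCC)cc1 | intermediate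
12 | (R)-γ-valerolactone, (5R)-5-methyloxolan-2-one | C[C@@H]1CCC(=O)O1 | starting material
13 | (5R)-5-methyloxolan-2-ol, anomer mixture | C[C@@H]1CCC(O)O1 | intermediate
14 | ethyl (2E,6R)-6-hydroxy-2-{(3R,4R)-5-[(4-methoxybenzyl)oxy]-2-oxo-3-(propan-2-yl)-4-[(triethylsilyl)oxy]pentyl}hept-2-enoate | COc1ccc(COC[C@H](O[Si](CC)(CC)CC)[C@@H](C(C)C)C(=O)C/C(C(=O)OCC)=C\CC[C@@H](C)O)cc1 | intermediate
15 | ethyl (2E,6R)-6-hydroxy-2-{(3R,4R)-4-hydroxy-5-[(4-methoxybenzyl)oxy]-2-oxo-3-(propan-2-yl)pentyl}hept-2-enoate | COc1ccc(COC[C@H](O)[C@@H](C(C)C)C(=O)C/C(C(=O)OCC)=C\CC[C@@H](C)O)cc1 | intermediate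
16 | ethyl (2E,6R)-2-{(2R,3S,4R)-2,4-dihydroxy-5-[(4-methoxybenzyl)oxy]-3-(propan-2-yl)pentyl}-6-hydroxyhept-2-enoate | COc1ccc(COC[C@H](O)[C@@H](C(C)C)[C@H](O)C/C(C(=O)OCC)=C\CC[C@@H](C)O)cc1 | intermediate
17 | ethyl (2E,6R)-6-hydroxy-2-({(4R,5S,6R)-6-{[(4-methoxybenzyl)oxy]methyl}-2,2-dimethyl-5-(propan-2-yl)-1,3-dioxan-4-yl}methyl)hept-2-enoate | CC1(C)O[C@@H](COCc2ccc(OC)cc2)[C@@H](C(C)C)[C@@H](C/C(C(=O)OCC)=C\CC[C@@H](C)O)O1 | intermediate
18 | (2E,6R)-2-({(4R,5S,6R)-6-{[(4-methoxybenzyl)oxy]methyl}-2,2-dimethyl-5-(propan-2-yl)-1,3-dioxan-4-yl}methyl)hept-2-ene-1,6-diol | CC1(C)O[C@@H](COCc2ccc(OC)cc2)[C@@H](C(C)C)[C@@H](C/C(CO)=C\CC[C@@H](C)O)O1 | intermediate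
19 | (2R,5E)-7-[(tert-butyldiphenylsilyl)oxy]-6-({(4R,5S,6R)-6-{[(4-methoxybenzyl)oxy]methyl}-2,2-dimethyl-5-(propan-2-yl)-1,3-dioxan-4-yl}methyl)hept-5-en-2-ol | CC1(C)O[C@@H](COCc2ccc(OC)cc2)[C@@H](C(C)C)[C@@H](C/C(CO[Si](c2ccccc2)(c2ccccc2)C(C)(C)C)=C\CC[C@@H](C)O)O1 | intermediate
20 | (2R,5E)-7-[(tert-butyldiphenylsilyl)oxy]-6-({(4R,5S,6R)-6-{[(4-methoxybenzyl)oxy]methyl}-2,2-dimethyl-5-(propan-2-yl)-1,3-dioxan-4-yl}methyl)hept-5-en-2-yl methanesulfonate | CC1(C)O[C@@H](COCc2ccc(OC)cc2)[C@@H](C(C)C)[C@@H](C/C(CO[Si](c2ccccc2)(c2ccccc2)C(C)(C)C)=C\CC[C@@H](C)OS(C)(=O)=O)O1 | intermediate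
21 | (2R,5E)-7-[(tert-butyldiphenylsilyl)oxy]-6-{[(4R,5S,6R)-6-(hydroxymethyl)-2,2-dimethyl-5-(propan-2-yl)-1,3-dioxan-4-yl]methyl}hept-5-en-2-yl methanesulfonate | CC1(C)O[C@@H](CO)[C@@H](C(C)C)[C@@H](C/C(CO[Si](c2ccccc2)(c2ccccc2)C(C)(C)C)=C\CC[C@@H](C)OS(C)(=O)=O)O1 | intermediate
22 | thioacetate: compound 21 with CH2OH replaced by CH2SC(O)CH3 (dioxane centres R,S,R as in 21, mesylate carbon R, olefin E) | CC1(C)O[C@@H](CSC(C)=O)[C@@H](C(C)C)[C@@H](C/C(CO[Si](c2ccccc2)(c2ccccc2)C(C)(C)C)=C\CC[C@@H](C)OS(C)(=O)=O)O1 | intermediate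
23 | mesylate thiol: compound 22 with the free CH2SH group | CC1(C)O[C@@H](CS)[C@@H](C(C)C)[C@@H](C/C(CO[Si](c2ccccc2)(c2ccccc2)C(C)(C)C)=C\CC[C@@H](C)OS(C)(=O)=O)O1 | intermediate
24 | (1R,4S,7E,10R,14S)-8-{[(tert-butyldiphenylsilyl)oxy]methyl}-4,12,12-trimethyl-14-(propan-2-yl)-11,13-dioxa-3-thiabicyclo[8.3.1]tetradec-7-ene | CC1(C)O[C@H]2CS[C@@H](C)CC/C=C(CO[Si](c3ccccc3)(c3ccccc3)C(C)(C)C)\C[C@@H](O1)[C@@H]2C(C)C | intermediate
25 | (1R,4S,7E,10R,14S)-8-{[(tert-butyldiphenylsilyl)oxy]methyl}-4,12,12-trimethyl-14-(propan-2-yl)-11,13-dioxa-3-thiabicyclo[8.3.1]tetradec-7-ene 3,3-dioxide | CC1(C)O[C@H]2CS(=O)(=O)[C@@H](C)CC/C=C(CO[Si](c3ccccc3)(c3ccccc3)C(C)(C)C)\C[C@@H](O1)[C@@H]2C(C)C | intermediate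
26 | α-bromo sulfone: compound 25 brominated at C2 of the bicycle (target C5), configuration at the CHBr carbon not defined | CC1(C)O[C@H]2C(Br)S(=O)(=O)[C@@H](C)CC/C=C(CO[Si](c3ccccc3)(c3ccccc3)C(C)(C)C)\C[C@@H](O1)[C@@H]2C(C)C | intermediate
27 | episulfone: cis-fused thiirane 1,1-dioxide spanning target C4 and C5 on the ten-membered ring of 28 | CC1(C)O[C@H]2C3C(C)(CC/C=C(CO[Si](c4ccccc4)(c4ccccc4)C(C)(C)C)\C[C@@H](O1)[C@@H]2C(C)C)S3(=O)=O | intermediate
28 | (1S,2Z,6E,9R,13S)-7-{[(tert-butyldiphenylsilyl)oxy]methyl}-3,11,11-trimethyl-13-(propan-2-yl)-10,12-dioxabicyclo[7.3.1]trideca-2,6-diene | CC1(C)O[C@H]2/C=C(/C)CC/C=C(CO[Si](c3ccccc3)(c3ccccc3)C(C)(C)C)\C[C@@H](O1)[C@@H]2C(C)C | intermediate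
29 | (1R,2S,3S,4Z,8E)-9-{[(tert-butyldiphenylsilyl)oxy]methyl}-5-methyl-2-(propan-2-yl)cyclodeca-4,8-diene-1,3-diol | O[C@H]1/C=C(/C)CC/C=C(CO[Si](c2ccccc2)(c2ccccc2)C(C)(C)C)\C[C@@H](O)[C@@H]1C(C)C | intermediate
30 | (1R,2S,3S,4Z,8E)-9-{[(tert-butyldiphenylsilyl)oxy]methyl}-5-methyl-2-(propan-2-yl)cyclodeca-4,8-diene-1,3-diyl diacetate | CC(=O)O[C@H]1/C=C(/C)CC/C=C(CO[Si](c2ccccc2)(c2ccccc2)C(C)(C)C)\C[C@@H](OC(C)=O)[C@@H]1C(C)C | intermediate
31 | (1R,2S,3S,4Z,8E)-9-(hydroxymethyl)-5-methyl-2-(propan-2-yl)cyclodeca-4,8-diene-1,3-diyl diacetate | CC(=O)O[C@H]1/C=C(/C)CC/C=C(CO)\C[C@@H](OC(C)=O)[C@@H]1C(C)C | intermediate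
32 | (1R,4Z,6S,7S,8R,10R)-10-(hydroxymethyl)-4-methyl-7-(propan-2-yl)-11-oxabicyclo[8.1.0]undec-4-ene-6,8-diyl diacetate | CC(=O)O[C@H]1/C=C(/C)CC[C@H]2O[C@@]2(CO)C[C@@H](OC(C)=O)[C@@H]1C(C)C | intermediate
33 | (1R,4Z,6S,7S,8R,10S)-10-formyl-4-methyl-7-(propan-2-yl)-11-oxabicyclo[8.1.0]undec-4-ene-6,8-diyl diacetate (CNP0145766.3) | CC(=O)O[C@H]1/C=C(/C)CC[C@H]2O[C@@]2(C=O)C[C@@H](OC(C)=O)[C@@H]1C(C)C | target

**Step count**

Total step count: 24. Longest linear sequence: 23 steps (steps 1–6 and 8–24; step 7 is a one-step branch).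

**Steps most likely to fail**

Step 19 (Ramberg–Bäcklund contraction). Bromination on the solid base may be too slow, so that the C5 carbanion expels the C6 ketal oxygen (β-elimination), or the bromo sulfone may equilibrate and give a mixture of olefin geometries. The fallback separates halogenation from extrusion. It sets out from sulfone 25: kinetic deprotonation at C5 with LiN(SiMe3)2 in THF at −78 °C, where the lithio sulfone does not eliminate, and quenching with C2Cl6 should give the isolated α-chloro sulfone F1 with the halogen in a defined position. Treatment of F1 with KOtBu in THF at −78 → 0 °C (classical two-stage Ramberg–Bäcklund reaction, homogeneous base, low temperature) should then give the episulfone and, after SO2 loss, return to diene 28.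

Step 17 (closure of the eleven-membered thioether). Intermolecular S-alkylation to oligomers, oxidative disulfide formation, or E2 loss of the secondary mesylate may outrun ring closure. The fallback reverses the polarity of the ring-closing pair, so that the ring closes at a primary carbon with no elimination-prone electrophile. It sets out from alcohol 19: Mitsunobu reaction with thioacetic acid (PPh3, DIAD) puts sulfur on C4 with inversion to give the secondary thioacetate F2; DDQ removes the PMB group to give the primary alcohol F3; MsCl/Et3N gives the primary mesylate F4. Cs2CO3 in degassed DMF/MeOH at high dilution then lets the secondary thiolate displace the primary mesylate and returns to thioether 24, with the same C4 configuration, since one inversion occurs in either order.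

Step 23 (Sharpless epoxidation). The conformational bias of the ten-membered ring may override tartrate control (poor facial selectivity), or the hindered olefin may react sluggishly. The fallback changes from electrophilic, hydroxyl-directed oxygen transfer to nucleophilic epoxidation of the enal. It sets out from allylic alcohol 31: MnO2 in CH2Cl2 should give the enal F5. Amine-catalysed epoxidation of this α-branched enal with 50% aq. H2O2 in dioxane, using 9-amino-9-deoxy-epi-quinidine as its trifluoroacetate salt (or the quinine-derived pseudo-enantiomer, whichever delivers the needed face), should give target 33 directly.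

Further compounds
F1 | step 19 | α-chloro sulfone: compound 25 chlorinated at C2 of the bicycle (target C5) | CC1(C)O[C@H]2C(Cl)S(=O)(=O)[C@@H](C)CC/C=C(CO[Si](c3ccccc3)(c3ccccc3)C(C)(C)C)\C[C@@H](O1)[C@@H]2C(C)C
F2 | step 17 | secondary thioacetate: compound 19 with the C4 hydroxyl replaced by SC(O)CH3 with inversion (S) | CC1(C)O[C@@H](COCc2ccc(OC)cc2)[C@@H](C(C)C)[C@@H](C/C(CO[Si](c2ccccc2)(c2ccccc2)C(C)(C)C)=C\CC[C@H](C)SC(C)=O)O1
F3 | step 17 | primary alcohol: F2 without the PMB group | CC1(C)O[C@@H](CO)[C@@H](C(C)C)[C@@H](C/C(CO[Si](c2ccccc2)(c2ccccc2)C(C)(C)C)=C\CC[C@H](C)SC(C)=O)O1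
F4 | step 17 | primary mesylate of F3 | CC1(C)O[C@@H](COS(C)(=O)=O)[C@@H](C(C)C)[C@@H](C/C(CO[Si](c2ccccc2)(c2ccccc2)C(C)(C)C)=C\CC[C@H](C)SC(C)=O)O1
F5 | step 23 | (1R,2S,3S,4Z,8E)-9-formyl-5-methyl-2-(propan-2-yl)cyclodeca-4,8-diene-1,3-diyl diacetate | CC(=O)O[C@H]1/C=C(/C)CC/C=C(C=O)\C[C@@H](OC(C)=O)[C@@H]1C(C)C
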